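**Plan**
Lettering: ring A is the benzo ring of the chromanone, ring C its O1–C2–C3–C4 heterocycle, ring B the aryl group on C3, and ring D the dimethylpyran fused to ring B.
Retrosynthesis: the 7-OH is masked as a TIPS ether and the C4 ketone is traced back to a cis C4 carbinol. Removing the C2–H, C3–H and C4–H bonds leads to an achiral isoflavone, which is cut at C3–C1' into a 3-iodochromone and a ring B/D boronate.
Forward: ring C is closed on ring A (enaminone, iodine) and ring D on ring B (propargyl ether Claisen cascade). The halves are joined at C3–C1', and only then is ring C reduced.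
Enabling feature: C3 lies between the C4 carbonyl and ring B, so the C3–H of the isoflavanone is acidic and C3 racemises through the C3=C4 enol. The C2=C3 bond of the isoflavone is a polarised vinylogous ester that accepts hydride at C2, whereas the ring D alkene is unpolarised.
Stereochemistry: one Ru/(S,S)-TsDPEN transfer hydrogenation sets C4 by catalyst control and C3 by dynamic kinetic resolution (cis). Reoxidation erases C4 and leaves (3S).

Key step: step 8

Assumption: the (S,S)-ligand is taken to give the (4S)-carbinol, as it does with 4-chromanone and other aryl alkyl ketones; if the sense were opposite, the (R,R)-ligand would be used in the same way.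

Step 1
Reactants: 1 2,4-dihydroxyacetophenone
Product: 2 1-[2-hydroxy-4-(triisopropylsilyloxy)phenyl]ethan-1-one
Conditions: TIPSCl, imidazole, CH2Cl2, 0 °C to rt
Reagents that add atoms: triisopropylsilyl chloride, CC(C)[Si](Cl)(C(C)C)C(C)C
Why: Chemoselective O-silylation; the 2-OH is hydrogen-bonded to the acetyl carbonyl and crowded by it, so the bulky silyl chloride should react only at the free, more acidic 4-OH.

Step 2
Reactants: 2 1-[2-hydroxy-4-(triisopropylsilyloxy)phenyl]ethan-1-one
Product: 3 (E)-3-(dimethylamino)-1-[2-hydroxy-4-(triisopropylsilyloxy)phenyl]prop-2-en-1-one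
Conditions: Me2NCH(OMe)2, toluene, 90 °C
Reagents that add atoms: N,N-dimethylformamide dimethyl acetal, COC(OC)N(C)C
Why: Enaminone condensation of a methyl ketone with an amide acetal, the standard entry to chromones, supplies the future C2, and the hindered TIPS ether should tolerate the methanol released.

Step 3
Reactants: 3 (E)-3-(dimethylamino)-1-[2-hydroxy-4-(triisopropylsilyloxy)phenyl]prop-2-en-1-one
Product: 4 3-iodo-7-(triisopropylsilyloxy)-4H-chromen-4-one
Conditions: I2, CHCl3, rt
Reagents that add atoms: iodine, II
Why: Gammill-type iodocyclisation; iodination of the enaminone α-carbon, addition of the phenol oxygen to the β-carbon and loss of dimethylamine close ring C and leave the iodide at C3 as coupling handle.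

Step 4
Reactants: 5 4-bromo-3-methoxyphenol; 6 3-chloro-3-methylbut-1-yne
Product: 7 1-bromo-2-methoxy-4-[(2-methylbut-3-yn-2-yl)oxy]benzene
Conditions: CuCl2·2H2O (cat.), DBU, MeCN, 0 °C
Reagents that add atoms: none
Why: Copper-catalysed O-propargylation of a phenol with a tertiary propargyl chloride (Godfrey etherification) should give the hindered aryl 1,1-dimethylpropargyl ether at low temperature without C-alkylation.

Step 5
Reactants: 7 1-bromo-2-methoxy-4-[(2-methylbut-3-yn-2-yl)oxy]benzene
Product: 9 6-bromo-7-methoxy-2,2-dimethyl-2H-chromene, via allenylphenol 8 (not isolated)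
Conditions: o-xylene, 145 °C
Reagents that add atoms: none
Why: Aromatic propargyl Claisen rearrangement to allenylphenol 8, then 1,5-hydrogen shift and oxa-6π electrocyclisation close ring D; the shift should go to the ortho carbon para to the methoxy group, because the other ortho carbon lies between two oxygens and the neighbouring bromine turns the methoxy methyl towards it.

Step 6
Reactants: 9 6-bromo-7-methoxy-2,2-dimethyl-2H-chromene; 10 bis(pinacolato)diboron
Product: 11 2-(7-methoxy-2,2-dimethyl-2H-chromen-6-yl)-4,4,5,5-tetramethyl-1,3,2-dioxaborolane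
Conditions: Pd(dppf)Cl2 (cat.), KOAc, 1,4-dioxane, 90 °C
Reagents that add atoms: none
Why: Miyaura borylation of an aryl bromide; the weak acetate base should suppress homocoupling, and the ring D alkene and the ethers are inert under these conditions.

Step 7
Reactants: 4 3-iodo-7-(triisopropylsilyloxy)-4H-chromen-4-one; 11 2-(7-methoxy-2,2-dimethyl-2H-chromen-6-yl)-4,4,5,5-tetramethyl-1,3,2-dioxaborolane
Product: 12 3-(7-methoxy-2,2-dimethyl-2H-chromen-6-yl)-7-(triisopropylsilyloxy)-4H-chromen-4-one
Conditions: Pd(OAc)2 (cat.), SPhos, K3PO4, THF/H2O (10:1), 50 °C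
Reagents that add atoms: none
Why: Suzuki–Miyaura coupling of a 3-iodochromone forms C3–C1'; the reactive carbon–iodine bond adds readily to zerovalent palladium and SPhos accommodates the ortho-methoxy boronate, so a mild phosphate base and low temperature should spare the pyranone ring and the aryl silyl ether.

Step 8
Reactants: 12 3-(7-methoxy-2,2-dimethyl-2H-chromen-6-yl)-7-(triisopropylsilyloxy)-4H-chromen-4-one
Product: 14 (3S,4S)-3-(7-methoxy-2,2-dimethyl-2H-chromen-6-yl)-7-(triisopropylsilyloxy)chroman-4-ol, via racemising isoflavanone 13 (not isolated)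
Conditions: RuCl(p-cymene)[(S,S)-TsDPEN] (5 mol %), HCO2H (6 equiv), Et3N (9 equiv), EtOAc, 45 °C
Reagents that add atoms: none
Why: Formate converts the ruthenium amide into the Ru–H/N–H species, which first delivers hydride to C2 of the vinylogous ester C2=C3–C4=O, and protonation of the resulting enol at C3 gives isoflavanone 13, which free Et3N keeps racemic through the C3=C4 enol. The same catalyst then reduces C4=O through the six-membered outer-sphere Ru–H/N–H transition state of the Noyori–Ikariya asymmetric transfer hydrogenation, the closest known reaction type being the one-pot conjugate reduction and dynamic kinetic resolution of isoflavones to cis-isoflavan-4-ols. No ring closes and no skeletal bond forms; only the C2–H, C3–H and C4–H bonds are made. C4 is set by the ligand, since the CH–π contact between p-cymene and ring A fixes the carbonyl face and (S,S)-TsDPEN should give (4S). C3 is set by the resolution, since only the (3S)-ketone holds ring B on the face away from the incoming hydride and is therefore reduced much faster, which places hydroxyl and aryl cis, while the (3R)-ketone is returned through the enol. The step needs chemoselectivity over the ring D alkene and the silyl ether; the first follows from the lack of polarisation of that styrene-type double bond towards an outer-sphere hydride, and the second from the bulk of TIPS in an amine-rich medium that should also keep the acid-labile benzylic carbinol from ionising.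

Step 9
Reactants: 14 (3S,4S)-3-(7-methoxy-2,2-dimethyl-2H-chromen-6-yl)-7-(triisopropylsilyloxy)chroman-4-ol
Product: 15 (3S)-3-(7-methoxy-2,2-dimethyl-2H-chromen-6-yl)-7-(triisopropylsilyloxy)chroman-4-one
Conditions: Dess–Martin periodinane, NaHCO3, CH2Cl2, 0 °C to rt
Reagents that add atoms: none
Why: Dess–Martin oxidation of a secondary benzylic alcohol runs fast under near-neutral conditions; the bicarbonate takes up the acetic acid, so C3 should not enolise, and the alkene and silyl ether are untouched while the auxiliary C4 centre is erased.

Step 10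
Reactants: 15 (3S)-3-(7-methoxy-2,2-dimethyl-2H-chromen-6-yl)-7-(triisopropylsilyloxy)chroman-4-one
Product: 16 (3S)-7-hydroxy-3-(7-methoxy-2,2-dimethyl-2H-chromen-6-yl)chroman-4-one
Conditions: Bu4NF/AcOH (1:1), THF, 0 °C; then pH 7 phosphate buffer
Reagents that add atoms: none
Why: Fluoride desilylation of an aryl silyl ether; the ether is para to the C4 carbonyl and thus strongly activated, so cleavage should be quick in the cold, and acetic acid protonates the phenoxide at once so that no base able to enolise C3 builds up.

**Compound list**
1 | 2,4-dihydroxyacetophenone | CC(=O)c1ccc(O)cc1O | starting material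
2 | 1-[2-hydroxy-4-(triisopropylsilyloxy)phenyl]ethan-1-one | CC(=O)c1ccc(O[Si](C(C)C)(C(C)C)C(C)C)cc1O | intermediate
3 | (E)-3-(dimethylamino)-1-[2-hydroxy-4-(triisopropylsilyloxy)phenyl]prop-2-en-1-one | CN(C)/C=C/C(=O)c1ccc(O[Si](C(C)C)(C(C)C)C(C)C)cc1O | intermediate
4 | 3-iodo-7-(triisopropylsilyloxy)-4H-chromen-4-one | O=C1C(I)=COc2cc(O[Si](C(C)C)(C(C)C)C(C)C)ccc12 | intermediate
5 | 4-bromo-3-methoxyphenol | COc1cc(O)ccc1Br | starting material
6 | 3-chloro-3-methylbut-1-yne | CC(C)(Cl)C#C | starting material
7 | 1-bromo-2-methoxy-4-[(2-methylbut-3-yn-2-yl)oxy]benzene | COc1cc(OC(C)(C)C#C)ccc1Br | intermediate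
8 | 4-bromo-5-methoxy-2-(3-methylbuta-1,2-dien-1-yl)phenol (allenylphenol, not isolated) | COc1cc(O)c(C=C=C(C)C)cc1Br | intermediate
9 | 6-bromo-7-methoxy-2,2-dimethyl-2H-chromene | COc1cc2OC(C)(C)C=Cc2cc1Br | intermediate
10 | bis(pinacolato)diboron | CC1(C)OB(OC1(C)C)B1OC(C)(C)C(C)(C)O1 | starting material
11 | 2-(7-methoxy-2,2-dimethyl-2H-chromen-6-yl)-4,4,5,5-tetramethyl-1,3,2-dioxaborolane | COc1cc2OC(C)(C)C=Cc2cc1B1OC(C)(C)C(C)(C)O1 | intermediate
12 | 3-(7-methoxy-2,2-dimethyl-2H-chromen-6-yl)-7-(triisopropylsilyloxy)-4H-chromen-4-one | COc1cc2OC(C)(C)C=Cc2cc1C1=COc2cc(O[Si](C(C)C)(C(C)C)C(C)C)ccc2C1=O | intermediate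
13 | (±)-3-(7-methoxy-2,2-dimethyl-2H-chromen-6-yl)-7-(triisopropylsilyloxy)chroman-4-one (racemising isoflavanone, not isolated) | COc1cc2c(cc1C1COc3cc(O[Si](C(C)C)(C(C)C)C(C)C)ccc3C1=O)C=CC(C)(C)O2 | intermediate
14 | (3S,4S)-3-(7-methoxy-2,2-dimethyl-2H-chromen-6-yl)-7-(triisopropylsilyloxy)chroman-4-ol (cis) | COc1cc2c(cc1[C@H]1COc3cc(O[Si](C(C)C)(C(C)C)C(C)C)ccc3[C@H]1O)C=CC(C)(C)O2 | intermediate
15 | (3S)-3-(7-methoxy-2,2-dimethyl-2H-chromen-6-yl)-7-(triisopropylsilyloxy)chroman-4-one | COc1cc2c(cc1[C@H]1COc3cc(O[Si](C(C)C)(C(C)C)C(C)C)ccc3C1=O)C=CC(C)(C)O2 | intermediate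
16 | (3S)-7-hydroxy-3-(7-methoxy-2,2-dimethyl-2H-chromen-6-yl)chroman-4-one | COc1cc2c(cc1[C@H]1COc3cc(O)ccc3C1=O)C=CC(C)(C)O2 | target

Total step count: 10. Longest linear sequence: 7 steps (steps 1, 2, 3, 7, 8, 9, 10, or equally steps 4, 5, 6, 7, 8, 9, 10).

**Steps most likely to fail**

Step 8. Hydride transfer to C2 may be slow on this electron-rich, ortho-substituted isoflavone, so the catalyst could decay before the ketone reduction is complete. Racemisation at C3 could also lag behind reduction and lower the enantio- and cis-selectivity. The fallback separates the two reductions. It sets out from 12, which undergoes stoichiometric 1,4-reduction with LiBH(s-Bu)3 in THF at −78 °C, and a proton quench gives 13, now isolated. Compound 13 alone is then submitted to the transfer-hydrogenative dynamic kinetic resolution with fresh RuCl(p-cymene)[(S,S)-TsDPEN], HCO2H and Et3N. The catalyst then has only the ketone to reduce, and the sequence returns to the route at 14. No compound outside the list is made (F0).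

Step 5. The sigmatropic shift may show poor regioselectivity between the two ortho positions, and the propargyl ether may degrade on heating. The fallback replaces the pericyclic ring closure by an ionic one and sets out from 5.
- Friedel–Crafts acylation with 3-methylbut-2-enoic acid in P2O5/MeSO3H at 70 °C is directed para to the methoxy group and ortho to the hydroxyl. Oxa-Michael closure follows and gives 6-bromo-7-methoxy-2,2-dimethylchroman-4-one F1.
- NaBH4 in MeOH reduces F1 to (±)-6-bromo-7-methoxy-2,2-dimethylchroman-4-ol F2.
- Dehydration with catalytic TsOH in toluene at reflux returns to the route at 9.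

Step 10. Fluoride or the liberated phenoxide may partly enolise C3, which would erode the configuration in the last operation. The fallback removes the silyl group while C3 cannot enolise and sets out from 14.
- Bu4NF/AcOH in THF gives (3S,4S)-3-(7-methoxy-2,2-dimethyl-2H-chromen-6-yl)chroman-4,7-diol F3.
- One equivalent of DDQ in 1,4-dioxane at rt then oxidises the para-hydroxybenzylic carbinol by hydride abstraction from C4 under non-basic conditions. Ring D, itself a typical product of DDQ dehydrogenation, should persist.
- This bypasses 15 and returns to the route at 16.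

**Further compounds**
F0 | step 8 | none | none
F1 | step 5 | 6-bromo-7-methoxy-2,2-dimethylchroman-4-one | COc1cc2OC(C)(C)CC(=O)c2cc1Br
F2 | step 5 | (±)-6-bromo-7-methoxy-2,2-dimethylchroman-4-ol | COc1cc2OC(C)(C)CC(O)c2cc1Br
F3 | step 10 | (3S,4S)-3-(7-methoxy-2,2-dimethyl-2H-chromen-6-yl)chroman-4,7-diol | COc1cc2c(cc1[C@H]1COc3cc(O)ccc3[C@H]1O)C=CC(C)(C)O2
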